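**Plan**

- Retrosynthesis: the protecting groups and the two hydrogens at C1 and C8a are removed first, which leads back to the 6H-isochromen-6-one 20. Ring B is then cut at C1–C8a and O2–C3 in one operation, giving alkynyl chloro enone 16 (as its silyl dienol ether 17) and a one-carbon formyl unit. 16 is cut at C4–C4a into ring A triflate 8 and dienyne 15.
- Enabling feature: C8a is the γ-carbon of the C6 enone of ring A (C5 carries Cl, C7 is quaternary, so no other enolisable position exists). A carbon placed on C8a holds its oxygen in 6-endo reach of C3 of the C3≡C4 alkyne on C4a, and that alkyne is polarised by the dienyl donor on C3 and the chloro enone acceptor on C4.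
- Forward order: ring A from (R)-carvone by cleavage of the C–C bond to the isopropenyl group (steps 1–6); side chain by two olefinations (steps 7–12); union at C4–C4a (step 13); ring B (step 15); 1,8a-reduction (step 16); deprotection (step 17). C1 enters at the aldehyde oxidation level and is taken down to CH2 in step 16.
- Stereochemistry: C13/C14 come from ethyl (S)-3-hydroxybutanoate by anti-selective alkylation. C7/C8 come from dihydroxylation anti to the carvone-derived acetoxy stereocentre, which is destroyed afterwards. C8a is set by substrate-controlled protonation anti to O8.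

Key step: step 15

Remark: isochromene numbering of the target (C1, O2, C3, C4, C4a, C5–C8, C8a; side chain C9–C15) is used for all ring A and bicyclic intermediates in the text; enolisable compounds are drawn as one tautomer; TBS = tert-butyldimethylsilyl.

**Route**

Step 1
Reactants: 1 (R)-(−)-carvone
Product: 2 (5R)-5-acetoxy-2-methylcyclohex-2-en-1-one
Conditions: O3, CH2Cl2/MeOH, −78 °C; then Ac2O, Et3N, DMAP (cat.), −78 °C → rt
Reagents that add atoms: ozone, [O-][O+]=O; methanol, CO
Why: the electron-rich isopropenyl group is ozonised in preference to the enone, and the α-methoxy hydroperoxide, once acetylated, undergoes Criegee rearrangement with retentive shift of the ring carbon to oxygen, so the carvone stereocentre becomes an acetoxy stereocentre of the same configuration.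

Step 2
Reactants: 2 (5R)-5-acetoxy-2-methylcyclohex-2-en-1-one
Product: 3 (1R,3R,4R)-3,4-dihydroxy-4-methyl-5-oxocyclohexyl acetate
Conditions: OsO4 (2 mol %), N-methylmorpholine N-oxide, acetone/H2O, 0 °C → rt
Reagents that add atoms: N-methylmorpholine N-oxide, C[N+]1([O-])CCOCC1; water, O
Why: Upjohn dihydroxylation adds both oxygens suprafacially to the C7=C8 bond (cis-diol) on the face anti to the acetoxy group, which shields its own face of C8 in either half-chair, so C7 and C8 are set by substrate control; the minor diastereomer should be removed here because it would become the enantiomer of 6 after step 4.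

Step 3
Reactants: 3 (1R,3R,4R)-3,4-dihydroxy-4-methyl-5-oxocyclohexyl acetate
Product: 5 (3aR,6R,7aR)-6-hydroxy-2,2,3a-trimethyltetrahydro-1,3-benzodioxol-4(3aH)-one, via triol 4 (not isolated)
Conditions: AcCl (0.3 equiv), MeOH, 0 °C → rt; evaporate; Me2C(OMe)2, PPTS (cat.), acetone, rt
Reagents that add atoms: 2,2-dimethoxypropane, COC(C)(C)OC
Why: acid-catalysed transesterification frees the alcohol without the base that would eliminate a β-acyloxy ketone, and the acetonide can form only on the cis-1,2-diol because the remaining hydroxyl is trans-1,3 to O8 and cannot be bridged.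

Step 4
Reactants: 5 (3aR,6R,7aR)-6-hydroxy-2,2,3a-trimethyltetrahydro-1,3-benzodioxol-4(3aH)-one
Product: 6 (3aR,7aR)-2,2,3a-trimethyldihydro-1,3-benzodioxole-4,6(3aH,5H)-dione
Conditions: Dess–Martin periodinane, NaHCO3, CH2Cl2, 0 °C → rt
Reagents that add atoms: none
Why: Dess–Martin oxidation of the secondary alcohol gives the 1,3-dione and removes the sacrificial stereocentre; the dione cannot aromatise because C7 is quaternary.

Step 5
Reactants: 6 (3aR,7aR)-2,2,3a-trimethyldihydro-1,3-benzodioxole-4,6(3aH,5H)-dione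
Product: 7 (3aR,7aR)-5-chloro-6-hydroxy-2,2,3a-trimethyl-7,7a-dihydro-1,3-benzodioxol-4(3aH)-one
Conditions: N-chlorosuccinimide (1.0 equiv), CH2Cl2, 0 °C
Reagents that add atoms: N-chlorosuccinimide, O=C1CCC(=O)N1Cl
Why: electrophilic chlorination of the enolised 1,3-dione occurs at the carbon between the two carbonyls (C5), the only nucleophilic position.

Step 6
Reactants: 7 (3aR,7aR)-5-chloro-6-hydroxy-2,2,3a-trimethyl-7,7a-dihydro-1,3-benzodioxol-4(3aH)-one
Product: 8 (3aR,7aR)-5-chloro-2,2,3a-trimethyl-4-oxo-3a,4,7,7a-tetrahydro-1,3-benzodioxol-6-yl trifluoromethanesulfonate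
Conditions: Tf2O, 2,6-lutidine, CH2Cl2, −78 °C
Reagents that add atoms: trifluoromethanesulfonic anhydride, O=S(=O)(OS(=O)(=O)C(F)(F)F)C(F)(F)F
Why: O-sulfonylation gives the vinylogous acyl triflate at the oxygen on C4a, which is flanked by a CH2 group, whereas the C6 carbonyl is shielded by the quaternary C7 and stays a ketone.

Step 7
Reactants: 9 ethyl (S)-3-hydroxybutanoate
Product: 10 ethyl (2S,3S)-3-hydroxy-2-methylbutanoate
Conditions: LiN(i-Pr)2 (2.2 equiv), THF, −78 → −20 °C; MeI, DMPU, −78 → 0 °C
Reagents that add atoms: iodomethane, CI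
Why: Fráter–Seebach alkylation: the chelated alkoxide-enolate dianion is methylated on the face away from the C3 methyl group, which gives the anti (2S,3S) product and sets C13 from C14.

Step 8
Reactants: 10 ethyl (2S,3S)-3-hydroxy-2-methylbutanoate
Product: 11 ethyl (2S,3S)-3-[(tert-butyldimethylsilyl)oxy]-2-methylbutanoate
Conditions: TBSCl, imidazole, DMF, rt
Reagents that add atoms: tert-butyldimethylsilyl chloride, CC(C)(C)[Si](C)(C)Cl
Why: standard silylation of the secondary alcohol, needed so that the aldehyde of step 9 cannot undergo retro-aldol cleavage or dehydration.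

Step 9
Reactants: 11 ethyl (2S,3S)-3-[(tert-butyldimethylsilyl)oxy]-2-methylbutanoate
Product: 12 (2S,3S)-3-[(tert-butyldimethylsilyl)oxy]-2-methylbutanal
Conditions: i-Bu2AlH (1.05 equiv), CH2Cl2, −78 °C; aq. sodium potassium tartrate
Reagents that add atoms: none
Why: partial reduction of the ester through the stable tetrahedral aluminium hemiacetal at low temperature gives the aldehyde, which is used at once to keep the α-stereocentre intact.

Step 10
Reactants: 12 (2S,3S)-3-[(tert-butyldimethylsilyl)oxy]-2-methylbutanal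
Product: 13 (2E,4R,5S)-5-[(tert-butyldimethylsilyl)oxy]-2,4-dimethylhex-2-enal
Conditions: 2-(triphenylphosphoranylidene)propanal (1.1 equiv), toluene, 90 °C
Reagents that add atoms: 2-(triphenylphosphoranylidene)propanal, CC(C=O)=P(c1ccccc1)(c1ccccc1)c1ccccc1
Why: Wittig reaction with a stabilised, weakly basic ylide forms the trisubstituted C11=C12 bond with E geometry and should not epimerise the α-stereocentre.

Step 11
Reactants: 13 (2E,4R,5S)-5-[(tert-butyldimethylsilyl)oxy]-2,4-dimethylhex-2-enal
Product: 14 tert-butyl{[(2S,3R,4E,6E)-3,5-dimethyl-9-(trimethylsilyl)nona-4,6-dien-8-yn-2-yl]oxy}dimethylsilane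
Conditions: diethyl [3-(trimethylsilyl)prop-2-yn-1-yl]phosphonate, LiN(SiMe3)2, THF, −78 → 0 °C; then 13
Reagents that add atoms: diethyl [3-(trimethylsilyl)prop-2-yn-1-yl]phosphonate, CCOP(=O)(CC#C[Si](C)(C)C)OCC
Why: Horner–Wadsworth–Emmons olefination with the preformed propargylic phosphonate anion should give the E-configured C9=C10 bond, and the anion is consumed before it can deprotonate the γ-stereocentre of the enal.

Step 12
Reactants: 14 tert-butyl{[(2S,3R,4E,6E)-3,5-dimethyl-9-(trimethylsilyl)nona-4,6-dien-8-yn-2-yl]oxy}dimethylsilane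
Product: 15 tert-butyl{[(2S,3R,4E,6E)-3,5-dimethylnona-4,6-dien-8-yn-2-yl]oxy}dimethylsilane
Conditions: K2CO3, MeOH, rt
Reagents that add atoms: none
Why: methanolysis cleaves the alkynyl C–Si bond selectively and leaves the secondary TBS ether in place.

Step 13
Reactants: 8 (3aR,7aR)-5-chloro-2,2,3a-trimethyl-4-oxo-3a,4,7,7a-tetrahydro-1,3-benzodioxol-6-yl trifluoromethanesulfonate; 15 tert-butyl{[(2S,3R,4E,6E)-3,5-dimethylnona-4,6-dien-8-yn-2-yl]oxy}dimethylsilane
Product: 16 (3aR,7aR)-6-[(3E,5E,7R,8S)-8-[(tert-butyldimethylsilyl)oxy]-5,7-dimethylnona-3,5-dien-1-yn-1-yl]-5-chloro-2,2,3a-trimethyl-7,7a-dihydro-1,3-benzodioxol-4(3aH)-one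
Conditions: PdCl2(PPh3)2 (5 mol %), CuI (10 mol %), i-Pr2NEt, THF, 0 °C → rt
Reagents that add atoms: none
Why: Sonogashira coupling of the vinylogous acyl triflate forms C4–C4a; the alkenyl C–Cl bond is inert under these conditions and the hindered tertiary amine cannot displace the triflate by addition–elimination.

Step 14
Reactants: 16 (3aR,7aR)-6-[(3E,5E,7R,8S)-8-[(tert-butyldimethylsilyl)oxy]-5,7-dimethylnona-3,5-dien-1-yn-1-yl]-5-chloro-2,2,3a-trimethyl-7,7a-dihydro-1,3-benzodioxol-4(3aH)-one
Product: 17 tert-butyldimethylsilyl dienol ether of 16 (C6–OSi, C5=C6 and C4a=C8a)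
Conditions: TBSOTf, Et3N, CH2Cl2, 0 °C
Reagents that add atoms: tert-butyldimethylsilyl trifluoromethanesulfonate, CC(C)(C)[Si](C)(C)OS(=O)(=O)C(F)(F)F
Why: soft enolisation by O-silylation and γ-deprotonation at C8a, the only acidic position because C7 is quaternary, gives the extended silyl dienol ether without forming a carbanion next to the C8 oxygen.

Step 15
Reactants: 17 tert-butyldimethylsilyl dienol ether of 16
Product: 20 (7R,8R)-5-chloro-7,8-(isopropylidenedioxy)-7-methyl-3-[(1E,3E,5R,6S)-6-[(tert-butyldimethylsilyl)oxy]-3,5-dimethylhepta-1,3-dien-1-yl]-7,8-dihydro-6H-isochromen-6-one, via dimethyl acetal 18 (not isolated), via hydroxymethylene enone 19 (not isolated)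
Conditions: HC(OMe)3 (3 equiv), TMSOTf (10 mol %), CH2Cl2, −78 °C; then H2O (3 equiv), Ph3PAuNTf2 (5 mol %), −78 °C → rt
Reagents that add atoms: trimethyl orthoformate, COC(OC)OC; water, O
Why: The dimethoxycarbenium ion formed from HC(OMe)3 and TMSOTf adds to the γ-carbon C8a of 17 and forms C1–C8a as acetal 18; the closest known type is the vinylogous Mukaiyama condensation of silyl dienol ethers with orthoformates. Hydrolysis gives the γ-formyl enone, which rests as hydroxymethylene enone 19, and its enol oxygen attacks C3 of the gold-activated alkyne to form O2–C3; the closest known type is the gold-catalysed cycloisomerisation of 2-alkynyl aryl aldehydes to 2-benzopyrylium and azaphilone cores. Ring B, the only ring closed, forms by 6-endo-dig oxyauration followed by protodeauration. No stereocentre is created: C8a is deliberately left trigonal (C1=C8a) so that its configuration is set in step 16, and C7 and C8 are not touched. The step needs γ- over α-attack, which the chlorine on C5 and the absence of any α′-hydrogen at the quaternary C7 secure. It also needs 6-endo over 5-exo closure, which the polarisation of C3≡C4 between the dienyl donor on C3 and the chloro enone on C4, together with the gain of the fully conjugated pyranylidene ketone, secures.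

Step 16
Reactants: 20 (7R,8R)-5-chloro-7,8-(isopropylidenedioxy)-7-methyl-3-[(1E,3E,5R,6S)-6-[(tert-butyldimethylsilyl)oxy]-3,5-dimethylhepta-1,3-dien-1-yl]-7,8-dihydro-6H-isochromen-6-one
Product: 21 (7R,8R,8aS)-5-chloro-7,8-(isopropylidenedioxy)-7-methyl-3-[(1E,3E,5R,6S)-6-[(tert-butyldimethylsilyl)oxy]-3,5-dimethylhepta-1,3-dien-1-yl]-1,7,8,8a-tetrahydro-6H-isochromen-6-one
Conditions: diethyl 2,6-dimethyl-1,4-dihydropyridine-3,5-dicarboxylate (Hantzsch ester, 1.2 equiv), (PhO)2P(O)OH (10 mol %), CH2Cl2, −40 → 0 °C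
Reagents that add atoms: none
Why: Proposed new method: protonation of the C6 carbonyl of 20 should give a 6-hydroxy-2-benzopyrylium ion with an aromatic ring B, the Hantzsch ester transfers hydride to its unsubstituted C1, and the resulting cross-conjugated trienol ketonises by protonation at C8a (the position that gives the cation stabilised by both oxygen donors) on the face anti to the C8 oxygen, the convex face of the cis-fused dioxolane, which places H8a cis to H8 and C1 cis to O8; the product is a far weaker base than 20 and should not be reduced further, and the closest known reaction type is the Brønsted-acid-catalysed Hantzsch ester reduction of benzopyrylium and isochromenylium ions.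

Step 17
Reactants: 21 (7R,8R,8aS)-5-chloro-7,8-(isopropylidenedioxy)-7-methyl-3-[(1E,3E,5R,6S)-6-[(tert-butyldimethylsilyl)oxy]-3,5-dimethylhepta-1,3-dien-1-yl]-1,7,8,8a-tetrahydro-6H-isochromen-6-one
Product: 22 (7R,8R,8aS)-5-chloro-7,8-dihydroxy-3-[(1E,3E,5R,6S)-6-hydroxy-3,5-dimethylhepta-1,3-dien-1-yl]-7-methyl-1,7,8,8a-tetrahydro-6H-isochromen-6-one
Conditions: TFA/H2O/THF (1:1:4), 0 °C → rt
Reagents that add atoms: none
Why: mild aqueous acid hydrolyses the acetonide and the secondary silyl ether in one operation; the vinylogous ester of ring B is stable to it, and the low temperature should avoid dehydration across C8–C8a and epimerisation at C8a.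

**Compound list**

1 | (R)-(−)-carvone, (5R)-2-methyl-5-(prop-1-en-2-yl)cyclohex-2-en-1-one | O=C1C[C@H](C(C)=C)CC=C1C | starting material
2 | (5R)-5-acetoxy-2-methylcyclohex-2-en-1-one | O=C1C[C@H](OC(C)=O)CC=C1C | intermediate
3 | (1R,3R,4R)-3,4-dihydroxy-4-methyl-5-oxocyclohexyl acetate (cis-diol, trans to the acetoxy group) | O=C1C[C@H](OC(C)=O)C[C@@H](O)[C@@]1(C)O | intermediate
4 | (2R,3R,5R)-2,3,5-trihydroxy-2-methylcyclohexan-1-one | O=C1C[C@H](O)C[C@@H](O)[C@@]1(C)O | intermediate
5 | (3aR,6R,7aR)-6-hydroxy-2,2,3a-trimethyltetrahydro-1,3-benzodioxol-4(3aH)-one | O=C1C[C@H](O)C[C@H]2OC(C)(C)O[C@@]12C | intermediate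
6 | (3aR,7aR)-2,2,3a-trimethyldihydro-1,3-benzodioxole-4,6(3aH,5H)-dione | O=C1CC(=O)C[C@H]2OC(C)(C)O[C@@]12C | intermediate
7 | (3aR,7aR)-5-chloro-6-hydroxy-2,2,3a-trimethyl-7,7a-dihydro-1,3-benzodioxol-4(3aH)-one (enol form of the chloro dione) | O=C1C(Cl)=C(O)C[C@H]2OC(C)(C)O[C@@]12C | intermediate
8 | (3aR,7aR)-5-chloro-2,2,3a-trimethyl-4-oxo-3a,4,7,7a-tetrahydro-1,3-benzodioxol-6-yl trifluoromethanesulfonate | O=C1C(Cl)=C(OS(=O)(=O)C(F)(F)F)C[C@H]2OC(C)(C)O[C@@]12C | intermediate
9 | ethyl (S)-3-hydroxybutanoate | CCOC(=O)C[C@H](C)O | starting material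
10 | ethyl (2S,3S)-3-hydroxy-2-methylbutanoate | CCOC(=O)[C@@H](C)[C@H](C)O | intermediate
11 | ethyl (2S,3S)-3-[(tert-butyldimethylsilyl)oxy]-2-methylbutanoate | CCOC(=O)[C@@H](C)[C@H](C)O[Si](C)(C)C(C)(C)C | intermediate
12 | (2S,3S)-3-[(tert-butyldimethylsilyl)oxy]-2-methylbutanal | O=C[C@@H](C)[C@H](C)O[Si](C)(C)C(C)(C)C | intermediate
13 | (2E,4R,5S)-5-[(tert-butyldimethylsilyl)oxy]-2,4-dimethylhex-2-enal | O=C/C(C)=C/[C@@H](C)[C@H](C)O[Si](C)(C)C(C)(C)C | intermediate
14 | tert-butyl{[(2S,3R,4E,6E)-3,5-dimethyl-9-(trimethylsilyl)nona-4,6-dien-8-yn-2-yl]oxy}dimethylsilane | C[Si](C)(C)C#C/C=C/C(C)=C/[C@@H](C)[C@H](C)O[Si](C)(C)C(C)(C)C | intermediate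
15 | tert-butyl{[(2S,3R,4E,6E)-3,5-dimethylnona-4,6-dien-8-yn-2-yl]oxy}dimethylsilane | C#C/C=C/C(C)=C/[C@@H](C)[C@H](C)O[Si](C)(C)C(C)(C)C | intermediate
16 | (3aR,7aR)-6-[(3E,5E,7R,8S)-8-[(tert-butyldimethylsilyl)oxy]-5,7-dimethylnona-3,5-dien-1-yn-1-yl]-5-chloro-2,2,3a-trimethyl-7,7a-dihydro-1,3-benzodioxol-4(3aH)-one | O=C1C(Cl)=C(C#C/C=C/C(C)=C/[C@@H](C)[C@H](C)O[Si](C)(C)C(C)(C)C)C[C@H]2OC(C)(C)O[C@@]12C | intermediate
17 | tert-butyldimethylsilyl dienol ether of 16 (C6–OSi, C5=C6 and C4a=C8a) | CC(C)(C)[Si](C)(C)OC1=C(Cl)C(C#C/C=C/C(C)=C/[C@@H](C)[C@H](C)O[Si](C)(C)C(C)(C)C)=C[C@H]2OC(C)(C)O[C@@]12C | intermediate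
18 | C8a-(dimethoxymethyl) enone, dimethyl acetal of the C1 aldehyde (C8a epimers) | COC(OC)C1C(C#C/C=C/C(C)=C/[C@@H](C)[C@H](C)O[Si](C)(C)C(C)(C)C)=C(Cl)C(=O)[C@]2(C)OC(C)(C)O[C@H]12 | intermediate
19 | C8a-(hydroxymethylene) enone, enol form of the C1 aldehyde | OC=C1C(C#C/C=C/C(C)=C/[C@@H](C)[C@H](C)O[Si](C)(C)C(C)(C)C)=C(Cl)C(=O)[C@]2(C)OC(C)(C)O[C@H]12 | intermediate
20 | (7R,8R)-5-chloro-7,8-(isopropylidenedioxy)-7-methyl-3-[(1E,3E,5R,6S)-6-[(tert-butyldimethylsilyl)oxy]-3,5-dimethylhepta-1,3-dien-1-yl]-7,8-dihydro-6H-isochromen-6-one | CC(/C=C/C1=CC2=C(Cl)C(=O)[C@]3(C)OC(C)(C)O[C@@H]3C2=CO1)=C\[C@@H](C)[C@H](C)O[Si](C)(C)C(C)(C)C | intermediate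
21 | (7R,8R,8aS)-5-chloro-7,8-(isopropylidenedioxy)-7-methyl-3-[(1E,3E,5R,6S)-6-[(tert-butyldimethylsilyl)oxy]-3,5-dimethylhepta-1,3-dien-1-yl]-1,7,8,8a-tetrahydro-6H-isochromen-6-one | CC(/C=C/C1=CC2=C(Cl)C(=O)[C@]3(C)OC(C)(C)O[C@@H]3[C@@H]2CO1)=C\[C@@H](C)[C@H](C)O[Si](C)(C)C(C)(C)C | intermediate
22 | (7R,8R,8aS)-5-chloro-7,8-dihydroxy-3-[(1E,3E,5R,6S)-6-hydroxy-3,5-dimethylhepta-1,3-dien-1-yl]-7-methyl-1,7,8,8a-tetrahydro-6H-isochromen-6-one | CC(/C=C/C1=CC2=C(Cl)C(=O)[C@](C)(O)[C@H](O)[C@@H]2CO1)=C\[C@@H](C)[C@H](C)O | target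

**Step count and risks**

Total step count: 17. Longest linear sequence: 11 steps (steps 1–6 and 13–17; the side-chain branch, steps 7–12 and 13–17, is equally long).

Steps most likely to fail:

1. Step 16 (Proposed new method). The hydride may be delivered to C3 or along the dienyl-stabilised cation instead of C1, the product may be reduced further, or the proton may reach C8a with poor facial selectivity. The fallback uses known reaction types, avoids hydride altogether and brings C1 in at the alcohol oxidation level. It sets out from 17. A lanthanide-triflate-catalysed aqueous Mukaiyama hydroxymethylation (aq. HCHO, Yb(OTf)3, THF/H2O) at the γ-carbon should give the C8a-hydroxymethyl enone F1. Gold-catalysed 6-endo-dig hydroalkoxylation (Ph3PAuNTf2, CH2Cl2) closes ring B; because the carbon electrophile is expected to enter anti to O8, this should give mainly the 8a-epimer F2 alongside 21. Treatment of the mixture with TBSOTf and Et3N erases the C8a centre in the silyl trienol ether F3. Protonolysis of F3 (PPTS, MeOH, −20 °C) then delivers the proton anti to the dioxolane, as in the main route, and the sequence comes back to the route at 21.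

2. Step 15. The carbenium ion may add at C5 or to the dienyne, the acidic second stage may open the acetonide or remove silyl groups before cyclisation, or the closure may go 5-exo. The fallback separates the two bond formations and changes the one-carbon donor. It sets out from 17. Vilsmeier–Haack formylation with (chloromethylene)dimethyliminium chloride in CH2Cl2 at 0 °C, followed by aqueous NaOAc, should give the isolable push–pull C8a-(dimethylaminomethylene) enaminone F4. Hydrolysis and cycloisomerisation in one flask (AgOTf, 10 mol %, AcOH/H2O, rt) pass through 19 and come back to the route at 20.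

3. Step 3. The β-hydroxy ketone may dehydrate during the acidic methanolysis or on handling. The fallback accepts the elimination and rebuilds the 1,3-dione from the enone. It sets out from 3. Acetonide formation with the acetate kept (Me2C(OMe)2, PPTS, acetone) gives the acetonide acetate F5. Deliberate β-elimination (DBU, CH2Cl2) gives the enone F6. Nucleophilic epoxidation (H2O2, NaOH, MeOH, 0 °C) gives the epoxy ketone F7, whose epoxide configuration is immaterial. Palladium-catalysed isomerisation of the α,β-epoxy ketone to the 1,3-diketone (Pd(PPh3)4, dppe, toluene, 80 °C) comes back to the route at 6.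

**Further compounds**

F1 | step 16 | C8a-(hydroxymethyl) enone (C8a epimers) | OCC1C(C#C/C=C/C(C)=C/[C@@H](C)[C@H](C)O[Si](C)(C)C(C)(C)C)=C(Cl)C(=O)[C@]2(C)OC(C)(C)O[C@H]12
F2 | step 16 | (7R,8R,8aR) 8a-epimer of 21 | CC(/C=C/C1=CC2=C(Cl)C(=O)[C@]3(C)OC(C)(C)O[C@@H]3[C@H]2CO1)=C\[C@@H](C)[C@H](C)O[Si](C)(C)C(C)(C)C
F3 | step 16 | tert-butyldimethylsilyl trienol ether of 21 (C6–OSi, C5=C6, C4a=C8a, C3=C4) | CC(/C=C/C1=CC2=C(CO1)[C@H]3OC(C)(C)O[C@@]3(C)C(O[Si](C)(C)C(C)(C)C)=C2Cl)=C\[C@@H](C)[C@H](C)O[Si](C)(C)C(C)(C)C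
F4 | step 15 | C8a-(dimethylaminomethylene) enaminone | CN(C)C=C1C(C#C/C=C/C(C)=C/[C@@H](C)[C@H](C)O[Si](C)(C)C(C)(C)C)=C(Cl)C(=O)[C@]2(C)OC(C)(C)O[C@H]12
F5 | step 3 | (3aR,6R,7aR)-2,2,3a-trimethyl-4-oxohexahydro-1,3-benzodioxol-6-yl acetate | O=C1C[C@H](OC(C)=O)C[C@H]2OC(C)(C)O[C@@]12C
F6 | step 3 | (3aR,7aR)-2,2,3a-trimethyl-7,7a-dihydro-1,3-benzodioxol-4(3aH)-one | O=C1C=CC[C@H]2OC(C)(C)O[C@@]12C
F7 | step 3 | 5,6-epoxide of F6 (epoxide configuration immaterial) | O=C1C2OC2C[C@H]3OC(C)(C)O[C@@]13C
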